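**Retrosynthetic overview**
- The strategy rests on the central C15=C15' alkene of (6R)-7',8'-dihydro-ε,ψ-carotene. It joins two unlike C20 halves: the ε half, which carries the only ring (cyclohexene C1–C6, stereocentre C6), and the acyclic half, whose C1'–C11' segment is a farnesyl unit.
- C11=C12 and C11'=C12' are made last, by double loss of benzenesulfinate from the C40 triene bis(phenyl sulfone) 22.
- C15=C15' comes from Ramberg–Bäcklund contraction of tris-sulfone 19, in which a sulfonyl tether links C15 and C15'.
- 19 comes from sulfide 17, built by two successive sulfone-carbanion alkylations of the C10 bis(chloroallyl) sulfide 13: C11'–C12' with farnesyl sulfone 4, then C11–C12 with the C15 ε-sulfone 7.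
- No ring is formed: the C1–C6 ring and its 6R centre are bought with (R)-α-ionone; 13 is made from isoprene monoxide.

Key step: step 11

Assumption: (R)-α-ionone of high enantiomeric purity and 2-methyl-2-vinyloxirane (the monoepoxide of isoprene) are purchased; carotenoid numbering (C1–C15, C1'–C15') is used throughout.

**Route**

Step 1
Reactants: 1 (2E,6E)-farnesol
Product: 2 (2E,6E)-farnesyl bromide
Conditions: PBr3 (0.4 equiv), Et2O, −10 °C to 0 °C
Reagents that add atoms: phosphorus tribromide, BrP(Br)Br
Why: Bromination of a primary allylic alcohol with PBr3 (SN2 displacement on the bromophosphite ester) at low temperature should proceed without allylic transposition or loss of the 2E geometry.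

Step 2
Reactants: 2 (2E,6E)-farnesyl bromide; 3 sodium benzenesulfinate
Product: 4 (2E,6E)-farnesyl phenyl sulfone
Conditions: PhSO2Na (1.3 equiv), DMF, rt
Reagents that add atoms: none
Why: SN2 S-alkylation of the sulfinate anion by a primary allylic bromide in a dipolar aprotic solvent should give the sulfone rather than the sulfinate ester, with both E alkenes untouched.

Step 3
Reactants: 5 (R)-α-ionone
Product: 6 vinyl-α-ionol (both epimers at the carbinol carbon C9)
Conditions: CH2=CHMgBr, THF, −30 °C to 0 °C; then aq. NH4Cl
Reagents that add atoms: vinylmagnesium bromide, C=C[Mg]Br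
Why: Grignard 1,2-addition to the enone carbonyl at low temperature is much faster than enolisation toward C6, so the 6R centre should be kept, and the new carbinol centre, formed without control, is erased in step 4.

Step 4
Reactants: 6 vinyl-α-ionol; 3 sodium benzenesulfinate
Product: 7 C15 ε-dienyl phenyl sulfone (9E)
Conditions: PhSO2Na (1.5 equiv), AcOH, rt; 9E isomer purified by chromatography or crystallisation
Reagents that add atoms: none
Why: Acid ionises the tertiary doubly allylic alcohol to a pentadienyl cation that sulfinate captures through sulfur at the unhindered terminal carbon (SN1' allylic transposition, reversible under the conditions), so the conjugated primary 9E sulfone should accumulate as the thermodynamic product while C6, which only flanks the cation, keeps its configuration.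

Step 5
Reactants: 8 2-methyl-2-vinyloxirane
Product: 9 (E)-4-chloro-2-methylbut-2-en-1-ol
Conditions: TiCl4, CH2Cl2, −85 °C; then 1 M aq. HCl
Reagents that add atoms: titanium tetrachloride (TiCl4), Cl[Ti](Cl)(Cl)Cl
Why: TiCl4 activates the vinyl epoxide and delivers chloride to the vinyl terminus (SN2' epoxide opening), which should give the E-trisubstituted chloro alcohol, the racemic epoxide centre being lost.

Step 6
Reactants: 9 (E)-4-chloro-2-methylbut-2-en-1-ol (2 equiv)
Product: 11 bis[(E)-4-hydroxy-3-methylbut-2-en-1-yl] sulfide, via sodium thiolate 10 (not isolated)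
Conditions: Na2S·9H2O (0.5 equiv), degassed MeOH/H2O, 0 °C to rt
Reagents that add atoms: sodium sulfide, [Na+].[Na+].[S-2]
Why: Two successive SN2 thioetherifications by the soft sulfide and thiolate nucleophiles at the primary allylic chloride should occur without transposition and leave the E alkenes and the free hydroxyl groups unchanged.

Step 7
Reactants: 11 bis[(E)-4-hydroxy-3-methylbut-2-en-1-yl] sulfide
Product: 13 bis[(E)-4-chloro-3-methylbut-2-en-1-yl] sulfide, via bis-mesylate 12 (not isolated)
Conditions: MsCl, 2,4,6-collidine, LiCl, DMF, 0 °C; used promptly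
Reagents that add atoms: lithium chloride, [Li+].[Cl-]; methanesulfonyl chloride, CS(=O)(=O)Cl (its chloride enters the same chloride pool)
Why: Mesylation followed by in situ SN2 mesylate–chloride exchange converts primary allylic alcohols into chlorides at 0 °C without transposition, and the E alkenes hold sulfur and the chloromethyl carbons apart so that no cyclic sulfonium salt can form.

Step 8
Reactants: 4 (2E,6E)-farnesyl phenyl sulfone; 13 bis[(E)-4-chloro-3-methylbut-2-en-1-yl] sulfide (4 equiv, excess recovered)
Product: 15 C25 chloro sulfide mono(phenyl sulfone), via lithiated farnesyl sulfone 14 (not isolated)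
Conditions: n-BuLi (1.0 equiv), THF, −78 °C; cannulated into 13 (4 equiv), THF, −78 °C to −20 °C
Reagents that add atoms: none
Why: The allylic sulfone carbanion is alkylated at its alpha carbon by a primary allylic chloride (Julia-type sulfone alkylation, SN2), inverse addition to an excess of the symmetrical dichloride should suppress double alkylation, and the new C11' centre forms as a racemate that is destroyed in step 12.

Step 9
Reactants: 7 C15 ε-dienyl phenyl sulfone; 15 C25 chloro sulfide mono(phenyl sulfone)
Product: 17 C40 sulfide bis(phenyl sulfone), via lithiated dienyl sulfone 16 (not isolated)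
Conditions: n-BuLi (1.0 equiv), THF, −78 °C; then 15, −78 °C to 0 °C
Reagents that add atoms: none
Why: The pentadienyl sulfone carbanion is alkylated at the carbon alpha to sulfur (Julia-type sulfone alkylation, SN2), the far less acidic C6–H is not touched, and the new C11 centre forms without control and is destroyed in step 12.

Step 10
Reactants: 17 C40 sulfide bis(phenyl sulfone)
Product: 19 C40 tris-sulfone, via sulfoxide 18 (not isolated)
Conditions: 30% H2O2 (2.5 equiv), (NH4)6Mo7O24·4H2O (5 mol%), EtOH/THF, 0 °C to rt
Reagents that add atoms: hydrogen peroxide, OO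
Why: Peroxomolybdate-catalysed oxidation by H2O2 (chemoselective sulfide-to-sulfone oxidation) attacks an electron-rich dialkyl sulfide and its sulfoxide far faster than unactivated trisubstituted alkenes, and the rapid second oxidation leaves the allylic sulfoxide little time for sulfoxide–sulfenate rearrangement.

Step 11
Reactants: 19 C40 tris-sulfone
Product: 22 C40 central triene bis(phenyl sulfone), via alpha-chloro sulfone 20 (not isolated), via episulfone 21 (not isolated)
Conditions: powdered KOH (excess), CCl4, t-BuOH/CH2Cl2, rt, argon, dark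
Reagents that add atoms: none
Why: Hydroxide in t-BuOH deprotonates one of the two central methylenes (C15 or C15', each alpha to the tether sulfone and allylic), the carbanion takes a chlorine from CCl4 to give alpha-chloro sulfone 20, and the carbanion then formed on the other side displaces chloride to close episulfone 21, which loses SO2 cheletropically and leaves the C15=C15' alkene. This is the Ramberg–Bäcklund reaction in its in situ halogenation form (Meyers variant), a known reaction of bis(allylic) sulfones that gives conjugated trienes. The only ring closed is the transient three-membered thiirane 1,1-dioxide, formed by 3-exo-tet attack of one central carbon on the chlorine-bearing other, and it is absent from the product. No stereocentre is created; the alkene should form mainly E through the less crowded trans-episulfone, and any 15Z isomer is corrected in step 13. The step needs halogenation at the central methylenes and not at the C11 and C11' methines: these are tertiary and shielded by the phenylsulfonyl group and the branched chain, so their carbanions should form and chlorinate more slowly, while the two phenylsulfonyl groups keep the chain unconjugated during the halogenation. Because sulfur already ties one ε-ring C20 half to one farnesyl-derived C20 half, only the cross-coupled C40 skeleton can result.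

Step 12
Reactants: 22 C40 central triene bis(phenyl sulfone)
Product: 24 (6R)-α-zeacarotene E/Z mixture, via monosulfone hexaene 23 (not isolated)
Conditions: NaOEt (10 equiv), EtOH/toluene, 60 °C, argon, dark; stopped at full conversion
Reagents that add atoms: none
Why: Ethoxide removes the C12 and C12' protons, which are allylic to the central triene, and benzenesulfinate leaves from C11 and C11' (double 1,2-dehydrosulfonylation, E2/E1cB), each elimination being driven by extension of the conjugated chain so that all C11/C11' epimers converge, while the protic medium and moderate temperature are chosen to keep deprotonation at C6 slow.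

Step 13
Reactants: 24 (6R)-α-zeacarotene E/Z mixture
Product: 25 (6R)-α-zeacarotene, all-E (target)
Conditions: heptane, reflux, N2, dark; then crystallisation
Reagents that add atoms: none
Why: Thermal E/Z equilibration of a polyene should relax the sterically hindered 11Z and 11'Z isomers and the central 15Z isomer to the thermodynamically favoured all-E form, which crystallises, while C6 is not involved.

**Compound list**
1 | (2E,6E)-farnesol | CC(C)=CCC/C(C)=C/CC/C(C)=C/CO | starting material
2 | (2E,6E)-farnesyl bromide | CC(C)=CCC/C(C)=C/CC/C(C)=C/CBr | intermediate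
3 | sodium benzenesulfinate | [Na+].[O-]S(=O)c1ccccc1 | starting material
4 | (2E,6E)-farnesyl phenyl sulfone, {[(2E,6E)-3,7,11-trimethyldodeca-2,6,10-trien-1-yl]sulfonyl}benzene | CC(C)=CCC/C(C)=C/CC/C(C)=C/CS(=O)(=O)c1ccccc1 | intermediate
5 | (R)-α-ionone, (3E)-4-[(1R)-2,6,6-trimethylcyclohex-2-en-1-yl]but-3-en-2-one | CC(=O)/C=C/[C@H]1C(C)=CCCC1(C)C | starting material
6 | vinyl-α-ionol, (1E)-3-methyl-1-[(1R)-2,6,6-trimethylcyclohex-2-en-1-yl]penta-1,4-dien-3-ol, both epimers at the carbinol carbon | C=CC(C)(O)/C=C/[C@H]1C(C)=CCCC1(C)C | intermediate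
7 | C15 ε-dienyl phenyl sulfone, {[(2E,4E)-3-methyl-5-[(1R)-2,6,6-trimethylcyclohex-2-en-1-yl]penta-2,4-dien-1-yl]sulfonyl}benzene | O=S(=O)(C/C=C(C)/C=C/[C@H]1C(C)=CCCC1(C)C)c1ccccc1 | intermediate
8 | 2-methyl-2-vinyloxirane (isoprene monoxide, racemic) | CC1(C=C)CO1 | starting material
9 | (E)-4-chloro-2-methylbut-2-en-1-ol | OC/C(C)=C/CCl | intermediate
10 | sodium (E)-4-hydroxy-3-methylbut-2-ene-1-thiolate (not isolated) | [Na+].[S-]C/C=C(C)/CO | intermediate
11 | bis[(E)-4-hydroxy-3-methylbut-2-en-1-yl] sulfide | OC/C(C)=C/CSC/C=C(C)/CO | intermediate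
12 | bis-mesylate of 11 (not isolated) | CS(=O)(=O)OC/C(C)=C/CSC/C=C(C)/COS(C)(=O)=O | intermediate
13 | bis[(E)-4-chloro-3-methylbut-2-en-1-yl] sulfide | ClC/C(C)=C/CSC/C=C(C)/CCl | intermediate
14 | farnesyl phenyl sulfone lithiated at the carbon alpha to sulfur (not isolated) | CC(C)=CCC/C(C)=C/CC/C(C)=C/C([Li])S(=O)(=O)c1ccccc1 | intermediate
15 | C25 chloro sulfide mono(phenyl sulfone): farnesyl sulfone alkylated at C11' by one arm of 13, allylic chloride left at C12; racemic at C11' | CC(C)=CCC/C(C)=C/CC/C(C)=C/C(S(=O)(=O)c1ccccc1)C/C(C)=C/CSC/C=C(C)/CCl | intermediate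
16 | sulfone 7 lithiated at the carbon alpha to sulfur (not isolated) | [Li]C(/C=C(C)/C=C/[C@H]1C(C)=CCCC1(C)C)S(=O)(=O)c1ccccc1 | intermediate
17 | C40 sulfide bis(phenyl sulfone): sulfide sulfur between C15 and C15', PhSO2 at C11 and C11' (epimer mixture there), 6R | CC(C)=CCC/C(C)=C/CC/C(C)=C/C(S(=O)(=O)c1ccccc1)C/C(C)=C/CSC/C=C(C)/CC(S(=O)(=O)c1ccccc1)/C=C(C)/C=C/[C@H]1C(C)=CCCC1(C)C | intermediate
18 | sulfoxide of 17 at the tether sulfur (not isolated) | CC(C)=CCC/C(C)=C/CC/C(C)=C/C(S(=O)(=O)c1ccccc1)C/C(C)=C/CS(=O)C/C=C(C)/CC(S(=O)(=O)c1ccccc1)/C=C(C)/C=C/[C@H]1C(C)=CCCC1(C)C | intermediate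
19 | C40 tris-sulfone: sulfonyl tether between C15 and C15', PhSO2 at C11 and C11' (epimer mixture), 6R | CC(C)=CCC/C(C)=C/CC/C(C)=C/C(S(=O)(=O)c1ccccc1)C/C(C)=C/CS(=O)(=O)C/C=C(C)/CC(S(=O)(=O)c1ccccc1)/C=C(C)/C=C/[C@H]1C(C)=CCCC1(C)C | intermediate
20 | alpha-chloro sulfone of 19, chlorine drawn at C15' (the C15 isomer behaves alike; not isolated) | CC(C)=CCC/C(C)=C/CC/C(C)=C/C(S(=O)(=O)c1ccccc1)C/C(C)=C/C(Cl)S(=O)(=O)C/C=C(C)/CC(S(=O)(=O)c1ccccc1)/C=C(C)/C=C/[C@H]1C(C)=CCCC1(C)C | intermediate
21 | episulfone (thiirane 1,1-dioxide) with ring carbons C15 and C15' (not isolated) | CC(C)=CCC/C(C)=C/CC/C(C)=C/C(S(=O)(=O)c1ccccc1)C/C(C)=C/C1C(/C=C(C)/CC(S(=O)(=O)c2ccccc2)/C=C(C)/C=C/[C@H]2C(C)=CCCC2(C)C)S1(=O)=O | intermediate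
22 | C40 central triene bis(phenyl sulfone), (6R,13E,15E,13'E)-11,11'-bis(phenylsulfonyl)-11,12,11',12',7',8'-hexahydro-ε,ψ-carotene, epimer mixture at C11 and C11' | CC(C)=CCC/C(C)=C/CC/C(C)=C/C(S(=O)(=O)c1ccccc1)C/C(C)=C/C=C/C=C(C)/CC(S(=O)(=O)c1ccccc1)/C=C(C)/C=C/[C@H]1C(C)=CCCC1(C)C | intermediate
23 | monosulfone hexaene: C11=C12 formed, PhSO2 still at C11' (the other order is equally possible; not isolated) | CC(C)=CCC/C(C)=C/CC/C(C)=C/C(S(=O)(=O)c1ccccc1)C/C(C)=C/C=C/C=C(C)/C=C/C=C(C)/C=C/[C@H]1C(C)=CCCC1(C)C | intermediate
24 | (6R)-α-zeacarotene as a mixture of E/Z isomers in the central polyene (geometry between C11' and C11 unassigned) | CC(C)=CCC/C(C)=C/CC/C(C)=C/C=CC(C)=CC=CC=C(C)C=C/C=C(C)/C=C/[C@H]1C(C)=CCCC1(C)C | intermediate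
25 | (6R)-α-zeacarotene, all-E-(6R)-7',8'-dihydro-ε,ψ-carotene | CC(C)=CCC/C(C)=C/CC/C(C)=C/C=C/C(C)=C/C=C/C=C(C)/C=C/C=C(C)/C=C/[C@H]1C(C)=CCCC1(C)C | target

**Step count**
Total: 13 steps. Longest linear sequence: 9 steps (8 → 9 → 11 → 13 → 15 → 17 → 19 → 22 → 24 → 25).

**Steps most likely to fail**

1. Step 11. Halogenation and carbanion chemistry at the C11 and C11' methines may compete with the central methylenes, and dichlorocarbene released from the trichloromethyl anion may add to the electron-rich trisubstituted alkenes. The fallback brings in the central triene ready-made, without a sulfur tether; it sets out from 4 and 7 and returns at 22. Commercial (2E,4E,6E)-2,7-dimethylocta-2,4,6-trienedial (O=C/C(C)=C/C=C/C=C(C)/C=O) is reduced with NaBH4 in MeOH/THF at 0 °C to (2E,4E,6E)-2,7-dimethylocta-2,4,6-triene-1,8-diol F1. PBr3 in Et2O/THF at −20 °C converts this into (2E,4E,6E)-1,8-dibromo-2,7-dimethylocta-2,4,6-triene F2, which is used at once. Lithiated 4 (n-BuLi, THF, −78 °C) is added to an excess of F2 to give the C25 allylic bromide F3. Lithiated 7 is then alkylated by F3 under the same conditions to give 22, from which steps 12 and 13 follow.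

2. Step 12. Once the polyene is complete the C6 proton is allylic to both the ring alkene and the chromophore; under hot alkoxide its removal may cause epimerisation at C6 or migration of the ring double bond into conjugation, and the elimination may stall after loss of one sulfonyl group. The fallback builds C11=C12 and C11'=C12' by Wittig olefination with methoxide at or below room temperature, conditions under which ε end groups are configurationally stable; it sets out from 6 and 2 and returns at 24. Alcohol 6 with PPh3·HBr in MeOH at rt should give the (6R)-C15 ε-dienyl triphenylphosphonium bromide F4. Its ylide (NaOMe, MeOH/CH2Cl2, 0 °C to rt) is condensed with an excess of the commercial C10 trienedial named above to give (6R)-12'-apo-ε-caroten-12'-al F5. Bromide 2 with PPh3 in toluene at rt gives (2E,6E)-farnesyltriphenylphosphonium bromide F6. The ylide of F6 (NaOMe, MeOH/CH2Cl2, rt) is condensed with F5 to give 24, which is equilibrated as in step 13.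

3. Step 4. The pentadienyl cation may lose the C6 proton and so erase the stereocentre, may be captured at C7, or may give an unfavourable proportion of the 9Z sulfone. The fallback forms C9=C10 by olefination and never generates a cation beside C6; it sets out from 5 and returns at 7. Ketone 5 is treated with the pre-formed sodium salt of triethyl phosphonoacetate (NaH, THF, 0 °C to rt, no excess base) in a Horner–Wadsworth–Emmons reaction to give ethyl (2E,4E)-3-methyl-5-[(1R)-2,6,6-trimethylcyclohex-2-en-1-yl]penta-2,4-dienoate F7, whose 9E isomer is separated by chromatography. DIBAL-H in toluene at −78 °C reduces it to the dienol F8. PBr3 in Et2O at −20 °C gives the dienyl bromide F9, and 3 in DMF at rt converts this into 7.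

**Further compounds**
F1 | step 11 | (2E,4E,6E)-2,7-dimethylocta-2,4,6-triene-1,8-diol | OC/C(C)=C/C=C/C=C(C)/CO
F2 | step 11 | (2E,4E,6E)-1,8-dibromo-2,7-dimethylocta-2,4,6-triene | BrC/C(C)=C/C=C/C=C(C)/CBr
F3 | step 11 | C25 allylic bromide: farnesyl phenyl sulfone alkylated at C11' by one end of F2, bromide at C12, racemic at C11' | CC(C)=CCC/C(C)=C/CC/C(C)=C/C(S(=O)(=O)c1ccccc1)C/C(C)=C/C=C/C=C(C)/CBr
F4 | step 12 | [(2E,4E)-3-methyl-5-[(1R)-2,6,6-trimethylcyclohex-2-en-1-yl]penta-2,4-dien-1-yl]triphenylphosphonium bromide | [Br-].C(/C=C(C)/C=C/[C@H]1C(C)=CCCC1(C)C)[P+](c1ccccc1)(c1ccccc1)c1ccccc1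
F5 | step 12 | (6R)-12'-apo-ε-caroten-12'-al | O=C/C(C)=C/C=C/C=C(C)/C=C/C=C(C)/C=C/[C@H]1C(C)=CCCC1(C)C
F6 | step 12 | (2E,6E)-farnesyltriphenylphosphonium bromide | [Br-].CC(C)=CCC/C(C)=C/CC/C(C)=C/C[P+](c1ccccc1)(c1ccccc1)c1ccccc1
F7 | step 4 | ethyl (2E,4E)-3-methyl-5-[(1R)-2,6,6-trimethylcyclohex-2-en-1-yl]penta-2,4-dienoate | CCOC(=O)/C=C(C)/C=C/[C@H]1C(C)=CCCC1(C)C
F8 | step 4 | (2E,4E)-3-methyl-5-[(1R)-2,6,6-trimethylcyclohex-2-en-1-yl]penta-2,4-dien-1-ol | OC/C=C(C)/C=C/[C@H]1C(C)=CCCC1(C)C
F9 | step 4 | (1R)-1-[(1E,3E)-5-bromo-3-methylpenta-1,3-dien-1-yl]-2,6,6-trimethylcyclohex-2-ene | BrC/C=C(C)/C=C/[C@H]1C(C)=CCCC1(C)C
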